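Readings and results were computed on assumed constants; the scatter is artificial.

The theta flask was mine to carry on to the asked time, and I reckoned it with a bracket.

| flask | starting material | reagent in the second phase | remark | time | volume of the second phase over the first |
|---|---|---|---|---|---|
| theta | 19 mM | 1.8 equiv | the very flask that is asked about, followed so far |  |  |
| beta | 19 mM | 2.7 equiv | run made earlier |  |  |
| flask | 19 mM | 1.80 equiv |  | 2.5 h | 0.50 |

theta run (percent of the starting material charged)

| time / min | target / % | starting material / % |
|---|---|---|
| 6.00 | 23.0 | 40.4 |
| 20.0 | 53.9 | 3.7 |
| 40.0 | 56.9 | 0.4 |
| 50.0 | 56.4 | 0.7 |
| 80.0 | 57.1 | 0 |

beta run (percent of the starting material charged)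

| time / h | target / % | starting material / % |
|---|---|---|
| 0.500 | 62.4 | 0.3 |
| 1.00 | 63.8 | 0 |
| 1.50 | 63.1 | 0 |
| 2.00 | 64.0 | 0.6 |
| 2.50 | 63.6 | 0 |

(scatter of a reading: 1 percentage point)

- percent here means starting material units held: one homo dimer counts as two
- in the second phase: reagent in the second phase; everything else is in the first
- charges count per volume of the first phase; a concentration in a rate is the amount of a species over the volume of its own phase; every rate counts per litre of the first phase
- steps thought possible: reagent in the reaction phase <-> reagent in the second phase; starting material + reagent in the reaction phase -> target; reagent in the reaction phase <-> dormant form; reagent in the reaction phase -> decomposed reagent; 2 starting material -> homo dimer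
- the earlier runs hold the two phases in the same ratio of volumes as the flask asked about

- the target standing at 2.5 h, as a percentage of the starting material charged
- part of the starting material charged that has reacted at 2.5 h

None of the listed steps uses up target, and the beta run agreed, reading 62.4% at 0.500 h and 63.6% at 2.50 h. So the target standing in the theta flask at a given time was a floor for y, and each reading of it carried the scatter. The step to homo dimer runs one way, so target could still gain from the free starting material but not from what had become dimer. The sum of target and free starting material at one time was therefore an upper bound. As read, it fell from 63.4% at 6.00 min to 57.6% at 20.0 min. Over the last 3 readings target averaged 56.8% and the sum 57.2%; this sum, target plus free starting material at one time, I called the ceiling. With the scatter of those means, my bracket for y ran from 56.2% to 58.0%. The free starting material averaged 0.367%, so I put cv at 99.6% or above.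

The forecast gave 56.9% and 99.9%, holding that “the plateau holds”, which placed its y inside my bracket. The flask gave 57.6% and 100%.

    reagent in the reaction phase ⇌ reagent in the second phase, rate k1*([reagent in the reaction phase] - [reagent in the second phase]/K1) per volume of the first phase (partition coefficient = 0.451, kL = 3.25 × 10⁻⁴ /s)
    starting material + reagent in the reaction phase → target (k = 0.220 /M/s)
    reagent in the reaction phase ⇌ dormant form (K = 7.60, k = 4.78 × 10⁻⁵ /s)
    reagent in the reaction phase → decomposed reagent (k = 3.66 × 10⁻⁵ /s)
    2 starting material → homo dimer (k = 0.0572 /M/s)

The ceiling stood below the charge because of the step to homo dimer: the same run without that step gives 100% of target, where this flask gives 57.6%. In this flask the ceiling was already 57.8% at 0.250 h, with target at 49.6%, and the final 57.6% lies between them. The neighbour flask, charged at 4.8 mM with the same equivalents, has its limiting reagent, starting material, at 0.11% at the asked time, so its floor of 70.5% meets a ceiling of 70.6%.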